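**Retrosynthetic overview**
1. Target ⇐ C1 ketone (Peterson methylenation) ⇐ C1 alcohol that already carries the ring B trans-8-bromo-9-chloride.
2. Ring B halides ⇐ bridged 1,9-epoxy bromo-ether ⇐ C1-hydroxy spiro alkene: tethered bromoetherification, then TiCl4 opening with retention. Direct BrCl addition to the spiro alkene is expected to give the trans-diaxial isomer, not the diequatorial pair of the target.
3. Ring A cis-bromohydrin and the C1 oxygen ⇐ α'-bromo spiro enone: ketoreductase dynamic kinetic resolution (C3, C4), then hydroxyl-directed epoxidation and hydride opening.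
4. Spiro enone ⇐ dimedone vinylogous ester: Pd-catalysed enantioselective decarboxylative allylation sets spiro C6; ring-closing metathesis closes ring B.
5. Ring order: ring A is present from the start (dimedone); ring B is formed second.

Locants for all spiro compounds follow one fixed spiro[5.5]undecane numbering: C1–C5 = ring A (C1 ends as C=CH2, C3 carbinol, C4 CHBr, C5 CMe2), C6 = spiro atom, C7–C11 = ring B (C7 CH2, C8 CHBr, C9 C(CH3)Cl).

Assumption: the sense of induction of (S)-t-BuPHOX in step 5 is taken by analogy with 2-alkylcyclohexanone allyl enol carbonates; if the antipode formed, the (R)-ligand would be used.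

**Step 1**
Reactants: 1 dimedone (5,5-dimethylcyclohexane-1,3-dione); 2 2-methylpropan-1-ol
Product: 3 3-isobutoxy-5,5-dimethylcyclohex-2-en-1-one
Conditions: TsOH·H2O (cat.), toluene, reflux, Dean–Stark
Reagents that add atoms: none
Why: Acid-catalysed enol etherification of the symmetric 1,3-dione (vinylogous ester formation) is driven by azeotropic removal of water; no stereocentre is formed.

**Step 2**
Reactants: 4 3-methylbut-3-en-1-ol
Product: 5 4-iodo-2-methylbut-1-ene
Conditions: PPh3, I2, imidazole, CH2Cl2, 0 °C → rt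
Reagents that add atoms: iodine (II)
Why: Appel-type iodination of an unhindered primary alcohol proceeds by SN2 on the alkoxyphosphonium ion; no stereocentre.

**Step 3**
Reactants: 3 3-isobutoxy-5,5-dimethylcyclohex-2-en-1-one; 5 4-iodo-2-methylbut-1-ene
Product: 7 rac-3-isobutoxy-5,5-dimethyl-6-(3-methylbut-3-en-1-yl)cyclohex-2-en-1-one, via lithium enolate 6 (not isolated)
Conditions: LiN(iPr)2, THF, −78 °C; then 5, −78 °C → rt
Reagents that add atoms: none
Why: Kinetic deprotonation of a vinylogous ester occurs at the α' carbon (C6) and SN2 enolate alkylation with the primary iodide follows; the product is racemic and its stereocentre is erased in step 4.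

**Step 4**
Reactants: 7 rac-3-isobutoxy-5,5-dimethyl-6-(3-methylbut-3-en-1-yl)cyclohex-2-en-1-one; 8 allyl chloroformate
Product: 10 allyl 5-isobutoxy-3,3-dimethyl-2-(3-methylbut-3-en-1-yl)cyclohexa-1,5-dien-1-yl carbonate, via lithium enolate 9 (not isolated)
Conditions: LiN(iPr)2, TMEDA, THF, −78 °C; then 8
Reagents that add atoms: none
Why: O-acylation of the fully substituted lithium enolate by the hard chloroformate (TMEDA-assisted) gives the allyl enol carbonate needed for decarboxylative allylation.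

**Step 5**
Reactants: 10 allyl 5-isobutoxy-3,3-dimethyl-2-(3-methylbut-3-en-1-yl)cyclohexa-1,5-dien-1-yl carbonate
Product: 11 (R)-6-allyl-3-isobutoxy-5,5-dimethyl-6-(3-methylbut-3-en-1-yl)cyclohex-2-en-1-one
Conditions: Pd2(dba)3 (2.5 mol %), (S)-t-BuPHOX (6 mol %), toluene, 25 °C
Reagents that add atoms: none
Why: Enantioselective decarboxylative allylic alkylation (Tsuji allylation): zerovalent palladium with the chiral P,N ligand forms a π-allyl/enolate pair and the ligand selects the enolate face, setting the quaternary carbon (the first stereocentre, later spiro C6).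

**Step 6**
Reactants: 11 (R)-6-allyl-3-isobutoxy-5,5-dimethyl-6-(3-methylbut-3-en-1-yl)cyclohex-2-en-1-one
Product: 12 (R)-3-isobutoxy-5,5,9-trimethylspiro[5.5]undeca-2,8-dien-1-one
Conditions: second-generation Grubbs catalyst (3 mol %), CH2Cl2, 40 °C
Reagents that add atoms: none
Why: Ring-closing metathesis between the allyl and the 1,1-disubstituted alkene closes ring B as a trisubstituted cyclohexene with loss of ethylene; C6 is untouched.

**Step 7**
Reactants: 12 (R)-3-isobutoxy-5,5,9-trimethylspiro[5.5]undeca-2,8-dien-1-one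
Product: 14 (S)-5,5,9-trimethylspiro[5.5]undeca-1,8-dien-3-one, via allylic alcohol 13 (not isolated)
Conditions: LiAlH4, Et2O, 0 °C; then 1 M HCl, rt
Reagents that add atoms: none
Why: Stork–Danheiser transposition: 1,2-reduction of the vinylogous ester, then acid hydrolysis of the enol ether with loss of water, gives the transposed enone; C6 keeps its configuration (the descriptor changes only through CIP priorities).

**Step 8**
Reactants: 14 (S)-5,5,9-trimethylspiro[5.5]undeca-1,8-dien-3-one
Product: 16 (6S)-4-bromo-5,5,9-trimethylspiro[5.5]undeca-1,8-dien-3-one (both C4 epimers), via silyl dienol ether 15 (not isolated)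
Conditions: Me3SiOTf, Et3N, CH2Cl2, 0 °C; then NBS, THF, −78 °C
Reagents that add atoms: N-bromosuccinimide (O=C1CCC(=O)N1Br)
Why: Because C6 is quaternary the enone can enolise only at C4, so electrophilic bromination of the cross-conjugated silyl dienol ether is regiospecific; C4 is not controlled here and is corrected in step 9.

**Step 9**
Reactants: 16 (6S)-4-bromo-5,5,9-trimethylspiro[5.5]undeca-1,8-dien-3-one (both C4 epimers)
Product: 17 (3R,4S,6S)-4-bromo-5,5,9-trimethylspiro[5.5]undeca-1,8-dien-3-ol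
Conditions: ketoreductase (NADPH-dependent, anti-Prelog, chosen from a commercial panel), NADP+ (cat.), iPrOH (10 vol %), triethanolamine–HCl buffer pH 8.5, 30 °C
Reagents that add atoms: none
Why: Enzymatic dynamic kinetic resolution: C4–H is the only acidic site and epimerises in the buffer, while the ketoreductase reduces only the (4S)-epimer from one carbonyl face, so the cis-bromohydrin (3R,4S) is set by the enzyme independently of the remote spiro centre.

**Step 10**
Reactants: 17 (3R,4S,6S)-4-bromo-5,5,9-trimethylspiro[5.5]undeca-1,8-dien-3-ol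
Product: 18 (1R,2S,3R,4S,6R)-4-bromo-1,2-epoxy-5,5,9-trimethylspiro[5.5]undec-8-en-3-ol (epoxide cis to the 3-OH)
Conditions: VO(acac)2 (3 mol %), t-BuOOH, CH2Cl2, 0 °C → rt
Reagents that add atoms: tert-butyl hydroperoxide (CC(C)(C)OO)
Why: Hydroxyl-directed vanadium-catalysed epoxidation delivers oxygen to C1=C2 on the face of the C3 hydroxyl and leaves the isolated ring B alkene untouched.

**Step 11**
Reactants: 18 (1R,2S,3R,4S,6R)-4-bromo-1,2-epoxy-5,5,9-trimethylspiro[5.5]undec-8-en-3-ol
Product: 19 (1S,3R,4S,6R)-4-bromo-5,5,9-trimethylspiro[5.5]undec-8-ene-1,3-diol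
Conditions: LiAlH4, THF, 0 °C
Reagents that add atoms: none
Why: Hydride opens the epoxide at C2 (trans-diaxial Fürst–Plattner opening; C1 is neopentyl), leaving the oxygen on C1 cis to the 3-OH, while the neopentyl secondary bromide is inert to SN2.

**Step 12**
Reactants: 19 (1S,3R,4S,6R)-4-bromo-5,5,9-trimethylspiro[5.5]undec-8-ene-1,3-diol
Product: 20 (1S,3R,4S,6R,8S,9S)-4,8-dibromo-1,9-epoxy-5,5,9-trimethylspiro[5.5]undecan-3-ol
Conditions: NBS (1.05 equiv), CH2Cl2, 0 °C, dark
Reagents that add atoms: N-bromosuccinimide (O=C1CCC(=O)N1Br)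
Why: Bromoetherification (cf. terpineol to bromocineole): bromonium formation is reversible and only the ion on the face opposite the C1 oxygen is trapped, by Markovnikov attack at C9 to give the 2-oxabicyclo[2.2.2]octane, which fixes Br at C8 trans to C1 and the C9–O bond cis to C1.

**Step 13**
Reactants: 20 (1S,3R,4S,6R,8S,9S)-4,8-dibromo-1,9-epoxy-5,5,9-trimethylspiro[5.5]undecan-3-ol
Product: 21 (1S,3R,4S,6R,8S,9S)-4,8-dibromo-3-[(tert-butyldimethylsilyl)oxy]-1,9-epoxy-5,5,9-trimethylspiro[5.5]undecane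
Conditions: t-BuMe2SiOTf, 2,6-lutidine, CH2Cl2, 0 °C
Reagents that add atoms: tert-butyldimethylsilyl triflate (CC(C)(C)[Si](C)(C)OS(=O)(=O)C(F)(F)F)
Why: Silylation of the only free hydroxyl (C3) differentiates the two ring A oxygens, since the C1 oxygen is tied up in the ether.

**Step 14**
Reactants: 21 (1S,3R,4S,6R,8S,9S)-4,8-dibromo-3-[(tert-butyldimethylsilyl)oxy]-1,9-epoxy-5,5,9-trimethylspiro[5.5]undecane
Product: 22 (1S,3R,4S,6R,8S,9S)-4,8-dibromo-3-[(tert-butyldimethylsilyl)oxy]-9-chloro-5,5,9-trimethylspiro[5.5]undecan-1-ol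
Conditions: TiCl4 (1.2 equiv), CH2Cl2, −78 °C; then aq. NaHCO3
Reagents that add atoms: titanium tetrachloride (Cl[Ti](Cl)(Cl)Cl)
Why: Lewis-acid ether cleavage with neighbouring-group participation: TiCl4 ionises the strained tertiary C9–O bond, the C8 bromine held anti-periplanar to it bridges, and chloride enters C9 on the face the oxygen left (double inversion, net retention), giving the trans-8-bromo-9-chloride with Cl cis to C1.

**Step 15**
Reactants: 22 (1S,3R,4S,6R,8S,9S)-4,8-dibromo-3-[(tert-butyldimethylsilyl)oxy]-9-chloro-5,5,9-trimethylspiro[5.5]undecan-1-ol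
Product: 23 (3R,4S,6R,8S,9S)-4,8-dibromo-3-[(tert-butyldimethylsilyl)oxy]-9-chloro-5,5,9-trimethylspiro[5.5]undecan-1-one
Conditions: Dess–Martin periodinane, CH2Cl2, rt
Reagents that add atoms: none
Why: Neutral Dess–Martin oxidation of the secondary C1 alcohol gives the ketone without touching the halides or the silyl ether; the C1 stereocentre is removed and the only enolisable neighbour (C2) is a CH2.

**Step 16**
Reactants: 23 (3R,4S,6R,8S,9S)-4,8-dibromo-3-[(tert-butyldimethylsilyl)oxy]-9-chloro-5,5,9-trimethylspiro[5.5]undecan-1-one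
Product: 25 (3R,4S,6S,8S,9S)-4,8-dibromo-9-chloro-5,5,9-trimethyl-1-methylidenespiro[5.5]undecan-3-ol, via beta-hydroxysilane 24 (not isolated)
Conditions: Me3SiCH2Li, CeCl3, THF, −78 → 0 °C; then 48% aq. HF, MeCN, rt
Reagents that add atoms: (trimethylsilyl)methyllithium (C[Si](C)(C)C[Li])
Why: Peterson olefination: the weakly basic organocerium reagent adds to the hindered, enolisable ketone and acid-induced elimination can only give the exocyclic alkene, with HF also removing the silyl ether; no stereocentre is affected.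

**Compound list**
1 | dimedone (5,5-dimethylcyclohexane-1,3-dione) | CC1(C)CC(=O)CC(=O)C1 | starting material
2 | 2-methylpropan-1-ol | CC(C)CO | starting material
3 | 3-isobutoxy-5,5-dimethylcyclohex-2-en-1-one | CC(C)COC1=CC(=O)CC(C)(C)C1 | intermediate
4 | 3-methylbut-3-en-1-ol | C=C(C)CCO | starting material
5 | 4-iodo-2-methylbut-1-ene | C=C(C)CCI | intermediate
6 | lithium 5-isobutoxy-3,3-dimethylcyclohexa-1,5-dien-1-olate (kinetic enolate of 3) | CC(C)COC1=CC(O[Li])=CC(C)(C)C1 | intermediate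
7 | rac-3-isobutoxy-5,5-dimethyl-6-(3-methylbut-3-en-1-yl)cyclohex-2-en-1-one | CC(C)COC1=CC(=O)C(CCC(C)=C)C(C)(C)C1 | intermediate
8 | allyl chloroformate | C=CCOC(=O)Cl | starting material
9 | lithium 5-isobutoxy-3,3-dimethyl-2-(3-methylbut-3-en-1-yl)cyclohexa-1,5-dien-1-olate (enolate of 7) | CC(C)COC1=CC(O[Li])=C(CCC(C)=C)C(C)(C)C1 | intermediate
10 | allyl 5-isobutoxy-3,3-dimethyl-2-(3-methylbut-3-en-1-yl)cyclohexa-1,5-dien-1-yl carbonate | CC(C)COC1=CC(OC(=O)OCC=C)=C(CCC(C)=C)C(C)(C)C1 | intermediate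
11 | (R)-6-allyl-3-isobutoxy-5,5-dimethyl-6-(3-methylbut-3-en-1-yl)cyclohex-2-en-1-one | O=C1C=C(OCC(C)C)CC(C)(C)[C@]1(CC=C)CCC(C)=C | intermediate
12 | (R)-3-isobutoxy-5,5,9-trimethylspiro[5.5]undeca-2,8-dien-1-one | O=C1C=C(OCC(C)C)CC(C)(C)[C@]12CCC(C)=CC2 | intermediate
13 | (6R)-3-isobutoxy-5,5,9-trimethylspiro[5.5]undeca-2,8-dien-1-ol (C1 epimers) | OC1C=C(OCC(C)C)CC(C)(C)[C@]12CCC(C)=CC2 | intermediate
14 | (S)-5,5,9-trimethylspiro[5.5]undeca-1,8-dien-3-one | C1=CC(=O)CC(C)(C)[C@]12CCC(C)=CC2 | intermediate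
15 | trimethyl{[(6S)-5,5,9-trimethylspiro[5.5]undeca-1,3,8-trien-3-yl]oxy}silane | C1=CC(O[Si](C)(C)C)=CC(C)(C)[C@]12CCC(C)=CC2 | intermediate
16 | (6S)-4-bromo-5,5,9-trimethylspiro[5.5]undeca-1,8-dien-3-one (C4 epimers) | C1=CC(=O)C(Br)C(C)(C)[C@]12CCC(C)=CC2 | intermediate
17 | (3R,4S,6S)-4-bromo-5,5,9-trimethylspiro[5.5]undeca-1,8-dien-3-ol | C1=C[C@@H](O)[C@@H](Br)C(C)(C)[C@]12CCC(C)=CC2 | intermediate
18 | (1R,2S,3R,4S,6R)-4-bromo-1,2-epoxy-5,5,9-trimethylspiro[5.5]undec-8-en-3-ol (epoxide cis to OH) | [C@@H]13O[C@H]3[C@@H](O)[C@@H](Br)C(C)(C)[C@]12CCC(C)=CC2 | intermediate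
19 | (1S,3R,4S,6R)-4-bromo-5,5,9-trimethylspiro[5.5]undec-8-ene-1,3-diol | O[C@H]1C[C@@H](O)[C@@H](Br)C(C)(C)[C@]12CCC(C)=CC2 | intermediate
20 | (1S,3R,4S,6R,8S,9S)-4,8-dibromo-1,9-epoxy-5,5,9-trimethylspiro[5.5]undecan-3-ol | O3[C@H]1C[C@@H](O)[C@@H](Br)C(C)(C)[C@]12CC[C@@]3(C)[C@@H](Br)C2 | intermediate
21 | (1S,3R,4S,6R,8S,9S)-4,8-dibromo-3-[(tert-butyldimethylsilyl)oxy]-1,9-epoxy-5,5,9-trimethylspiro[5.5]undecane | O3[C@H]1C[C@@H](O[Si](C)(C)C(C)(C)C)[C@@H](Br)C(C)(C)[C@]12CC[C@@]3(C)[C@@H](Br)C2 | intermediate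
22 | (1S,3R,4S,6R,8S,9S)-4,8-dibromo-3-[(tert-butyldimethylsilyl)oxy]-9-chloro-5,5,9-trimethylspiro[5.5]undecan-1-ol | O[C@H]1C[C@@H](O[Si](C)(C)C(C)(C)C)[C@@H](Br)C(C)(C)[C@]12CC[C@](C)(Cl)[C@@H](Br)C2 | intermediate
23 | (3R,4S,6R,8S,9S)-4,8-dibromo-3-[(tert-butyldimethylsilyl)oxy]-9-chloro-5,5,9-trimethylspiro[5.5]undecan-1-one | O=C1C[C@@H](O[Si](C)(C)C(C)(C)C)[C@@H](Br)C(C)(C)[C@]12CC[C@](C)(Cl)[C@@H](Br)C2 | intermediate
24 | (3R,4S,6R,8S,9S)-4,8-dibromo-3-[(tert-butyldimethylsilyl)oxy]-9-chloro-5,5,9-trimethyl-1-[(trimethylsilyl)methyl]spiro[5.5]undecan-1-ol (C1 epimers) | C[Si](C)(C)CC1(O)C[C@@H](O[Si](C)(C)C(C)(C)C)[C@@H](Br)C(C)(C)[C@]12CC[C@](C)(Cl)[C@@H](Br)C2 | intermediate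
25 | (3R,4S,6S,8S,9S)-4,8-dibromo-9-chloro-5,5,9-trimethyl-1-methylidenespiro[5.5]undecan-3-ol (chamigrene numbering: 2S,3S,6S,9R,10S) | C=C1C[C@@H](O)[C@@H](Br)C(C)(C)[C@]12CC[C@](C)(Cl)[C@@H](Br)C2 | target

**Totals**
Total step count: 16. Longest linear sequence: 15 steps (steps 1 and 3–16, from dimedone 1); step 2 is a one-step side branch.

**Three steps most likely to fail, with fallbacks**

Step 9 (the ketoreductase may accept the hindered α'-bromo enone poorly, or C4 may epimerise too slowly for a dynamic resolution). The fallback separates reduction from resolution and sets out from 16. iBu2AlH (CH2Cl2, −78 °C) adds hydride anti to the C–Br bond of each epimer and gives 17 mixed with its cis-bromohydrin diastereomer (3S,4R,6S)-4-bromo-5,5,9-trimethylspiro[5.5]undeca-1,8-dien-3-ol F1. A lipase (Burkholderia cepacia lipase, vinyl acetate, MTBE, 30 °C) acetylates the (3R)-alcohol selectively to (3R,4S,6S)-4-bromo-5,5,9-trimethylspiro[5.5]undeca-1,8-dien-3-yl acetate F2. Unreacted F1 is separated, re-oxidised with Dess–Martin periodinane to 16 and recycled. K2CO3/MeOH on F2 returns 17, where the route is rejoined.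

Step 11 (LiAlH4 has to open the epoxide at C2 only and spare the C4 bromide). The fallback brings in the C1 oxygen by a silicon tether and sets out from 17. ClSiHMe2/Et3N gives the dimethylsilyl ether of 17 F3. Pt2[(CH2=CHSiMe2)2O]3 (cat., toluene, 60 °C) effects intramolecular hydrosilylation to the cis-fused oxasilolane (Si on C1, O on C3) F4. Tamao oxidation (H2O2, KF, KHCO3, THF/MeOH) with retention gives 19, where the route is rejoined.

Step 14 (least precedented: chloride must return to C9 with retention and without elimination, and the silyl ether must survive TiCl4). The fallback is an alkoxide-directed bromochlorination that never passes through the bridged ether; it sets out from 18. t-BuMe2SiOTf/2,6-lutidine gives the tert-butyldimethylsilyl ether of 18 F5. LiAlH4 opens it at C2 to (1S,3R,4S,6R)-4-bromo-3-[(tert-butyldimethylsilyl)oxy]-5,5,9-trimethylspiro[5.5]undec-8-en-1-ol F6. F6 is treated with ClTi(OiPr)3 and NBS (CH2Cl2/hexane, −20 °C): the titanium-bound C1 oxygen hands chloride to C9 on its own face while bromine adds to C8 from the other face, giving 22, where the route is rejoined. This also by-passes the strained bridged ether of step 12.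

**Further compounds**
F1 | step 9 | (3S,4R,6S)-4-bromo-5,5,9-trimethylspiro[5.5]undeca-1,8-dien-3-ol | C1=C[C@H](O)[C@H](Br)C(C)(C)[C@]12CCC(C)=CC2
F2 | step 9 | (3R,4S,6S)-4-bromo-5,5,9-trimethylspiro[5.5]undeca-1,8-dien-3-yl acetate | C1=C[C@@H](OC(C)=O)[C@@H](Br)C(C)(C)[C@]12CCC(C)=CC2
F3 | step 11 | dimethylsilyl ether of 17 | C1=C[C@@H](O[SiH](C)C)[C@@H](Br)C(C)(C)[C@]12CCC(C)=CC2
F4 | step 11 | cis-fused oxasilolane from F3 (Si on C1, O on C3) | [C@H]13C[C@@H](O[Si]3(C)C)[C@@H](Br)C(C)(C)[C@]12CCC(C)=CC2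
F5 | step 14 | tert-butyldimethylsilyl ether of 18 | [C@@H]13O[C@H]3[C@@H](O[Si](C)(C)C(C)(C)C)[C@@H](Br)C(C)(C)[C@]12CCC(C)=CC2
F6 | step 14 | (1S,3R,4S,6R)-4-bromo-3-[(tert-butyldimethylsilyl)oxy]-5,5,9-trimethylspiro[5.5]undec-8-en-1-ol | O[C@H]1C[C@@H](O[Si](C)(C)C(C)(C)C)[C@@H](Br)C(C)(C)[C@]12CCC(C)=CC2
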